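The seven-membered ring (C1, C5–C10) is disconnected at C7–C8 and C1–C10. A chiral rhodium vinylcarbene cyclopropanates the vinyl group of an enantiopure 2-vinylcyclopentene and the resulting cis-divinylcyclopropane undergoes a Cope shift, so a single operation closes the cycloheptadiene onto the five-membered ring and sets quaternary C1. The step exploits the fact that quaternary C1 adjoins ring-fusion C5 and that C8=C9 (the later epoxide) is trisubstituted with C14 on C8, which can arrive as an ester; the second alkene formed, C5=C6, later delivers 5α-H and 6α-O. The precursor is the (S)-triethylsilyl ether of 3-methyl-2-vinylcyclopent-2-en-1-ol; triethylsilyl is chosen so that C4 can later be unmasked beside a C6 tert-butyldimethylsilyl ether.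

Key step: step 6

Convention: daucane numbering is used throughout (five-membered ring C1–C5, seven-membered ring C1, C5–C10, C14 on C8, C15 on C1); β is the face of the C15 methyl; compounds that do not yet carry the isopropyl group (C11–C13) are named as 11,12,13-trinordaucanes.

Assumption: the vinylcarbene is taken to show the same facial sense with the prolinate catalyst as the aryl carbene/styrene benchmark ((S)-catalyst gives the (1R,2S)-1,2-diaryl E-cyclopropane), which points to Rh2(S-DOSP)4 for cyclopropane 10; were the sense the reverse, the antipodal catalyst would be used with nothing else changed.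

Step 1
Reactants: 1 3-methylcyclopent-2-en-1-one
Product: 3 2-bromo-3-methylcyclopent-2-en-1-one, via dibromoketone 2 (not isolated)
Conditions: Br2, CH2Cl2, 0 °C; then Et3N, 0 °C → rt
Reagents that add atoms: bromine, BrBr
Why: Bromination–dehydrobromination of an enone: electrophilic addition of bromine across C2=C3, then amine-induced E1cB loss of HBr (acidic C2–H, tertiary C3 bromide) gives the α-bromoenone; no stereocentre remains.

Step 2
Reactants: 3 2-bromo-3-methylcyclopent-2-en-1-one
Product: 4 (S)-2-bromo-3-methylcyclopent-2-en-1-ol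
Conditions: (R)-2-methyl-CBS-oxazaborolidine (20 mol %), BH3·SMe2, THF, −20 °C
Reagents that add atoms: none
Why: Corey–Bakshi–Shibata reduction, for which α-bromoenones are well-suited substrates: the bromoalkene arm acts as the large group and the CH2 arm as the small one, so the (R)-catalyst should deliver hydride to the face that gives the (S)-carbinol (the later C4).

Step 3
Reactants: 4 (S)-2-bromo-3-methylcyclopent-2-en-1-ol
Product: 5 (S)-[(2-bromo-3-methylcyclopent-2-en-1-yl)oxy]triethylsilane
Conditions: Et3SiCl, imidazole, DMF, 0 °C → rt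
Reagents that add atoms: chlorotriethylsilane, CC[Si](Cl)(CC)CC
Why: Imidazole-promoted silylation of a secondary alcohol; the C–O bond is not touched, so the stereocentre is retained.

Step 4
Reactants: 5 (S)-[(2-bromo-3-methylcyclopent-2-en-1-yl)oxy]triethylsilane; 6 tributyl(vinyl)stannane
Product: 7 (S)-triethyl[(3-methyl-2-vinylcyclopent-2-en-1-yl)oxy]silane
Conditions: Pd(PPh3)4 (5 mol %), PhMe, 100 °C
Reagents that add atoms: none
Why: Stille coupling (oxidative addition into the alkenyl C–Br bond, vinyl transfer from tin, reductive elimination) under neutral, fluoride-free conditions that leave the silyl ether and the stereocentre untouched.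

Step 5
Reactants: 8 methyl but-3-enoate
Product: 9 methyl 2-diazobut-3-enoate
Conditions: p-ABSA, DBU, MeCN, 0 °C; cold pentane extract used at once
Reagents that add atoms: 4-acetamidobenzenesulfonyl azide, CC(=O)Nc1ccc(cc1)S(=O)(=O)N=[N+]=[N-]
Why: Direct diazo transfer to the α-carbon of the dienolate of a β,γ-unsaturated ester, the usual entry to vinyldiazoacetates; the product is kept cold and used immediately because the parent compound cyclises to a pyrazole on standing.

Step 6
Reactants: 7 (S)-triethyl[(3-methyl-2-vinylcyclopent-2-en-1-yl)oxy]silane; 9 methyl 2-diazobut-3-enoate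
Product: 11 methyl (1R,4S)-4β-(triethylsilyloxy)-11,12,13-trinordauca-5,8-dien-14-oate, via cis-divinylcyclopropane 10 (not isolated)
Conditions: Rh2(S-DOSP)4 (1 mol %), 9 (2.5 equiv, slow addition), pentane, −40 °C → rt; then PhMe, 90 °C
Reagents that add atoms: none
Why: The rhodium-bound donor/acceptor vinylcarbene from 9 adds end-on to the unhindered monosubstituted alkene C6=C7 of 7 (the tetrasubstituted C1=C5 is too hindered), forming C7–C8 and C6–C8 with the carbene vinyl group cis to the cyclopentenyl group, as is general for donor/acceptor carbenes, and the cis-divinylcyclopropane 10 then undergoes a [3,3]-sigmatropic shift that breaks C6–C8 and forms C1–C10. The closest known reaction type is the tandem cyclopropanation/Cope rearrangement (formal [4+3] annulation) of vinylcarbenes with dienes, which includes 1-methyl-2-vinylcycloalkenes that give angular-methyl quaternary centres. The three-membered ring is closed by [2+1] carbene transfer and opened again, and the seven-membered ring (C1, C5–C10) is closed in the sigmatropic step through the boat (endo,endo) transition state, the only one that leads to the cis,cis-diene C5=C6/C8=C9. The single new stereocentre, C1, is fixed by the catalyst-set configuration of 10 (6S,8S), because the boat lets C10 reach only one face of C1; in that transition state the (S)-silyloxy group at C4 lies on the face away from the incoming C10, so the C15 methyl ends cis to the C4 oxygen. The step needs site selectivity for the vinyl group, E-selective cyclopropanation and catalyst-over-substrate facial control, which the steric difference between the two alkenes, the carbene class and the chiral catalyst respectively should secure. The C1 methyl points into the boat and raises the barrier, hence the heating phase after carbene transfer.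

Step 7
Reactants: 11 methyl (1R,4S)-4β-(triethylsilyloxy)-11,12,13-trinordauca-5,8-dien-14-oate
Product: 13 methyl 6α-hydroxy-4β-(triethylsilyloxy)-5α-11,12,13-trinordauc-8-en-14-oate, via C6-alkylborane 12 (not isolated)
Conditions: BH3·THF, THF, 0 °C; then 3 M NaOH, 30% H2O2, 0 °C
Reagents that add atoms: borane–THF, [BH3-][O+]1CCCC1 (boron retained in 12 only); hydrogen peroxide, OO
Why: Hydroboration–oxidation: the electron-rich trisubstituted C5=C6 should react in preference to the electron-poor enoate C8=C9, boron going to the less substituted C6 and hydrogen to C5 in a syn addition on the α face (the β face carries the C15 methyl and the C4 silyloxy group, the same bias that gives 5α-H/6α-OH from Δ5-steroids), and oxidation with retention then gives 5α-H and 6α-OH.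

Step 8
Reactants: 13 methyl 6α-hydroxy-4β-(triethylsilyloxy)-5α-11,12,13-trinordauc-8-en-14-oate
Product: 14 methyl 6α-(tert-butyldimethylsilyloxy)-4β-(triethylsilyloxy)-5α-11,12,13-trinordauc-8-en-14-oate
Conditions: TBSOTf, 2,6-lutidine, CH2Cl2, −78 → 0 °C
Reagents that add atoms: tert-butyldimethylsilyl trifluoromethanesulfonate, CC(C)(C)[Si](C)(C)OS(=O)(=O)C(F)(F)F
Why: Silyl triflate silylation of a hindered secondary alcohol under non-nucleophilic base; ester, enoate and the triethylsilyl ether are inert and no stereocentre is affected.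

Step 9
Reactants: 14 methyl 6α-(tert-butyldimethylsilyloxy)-4β-(triethylsilyloxy)-5α-11,12,13-trinordauc-8-en-14-oate
Product: 15 6α-(tert-butyldimethylsilyloxy)-4β-(triethylsilyloxy)-5α-11,12,13-trinordauc-8-en-14-ol
Conditions: DIBAL-H (2.5 equiv), CH2Cl2, −78 °C
Reagents that add atoms: none
Why: 1,2-Reduction of a conjugated methyl ester to the primary allylic alcohol by an aluminium hydride; silyl ethers and the alkene are inert.

Step 10
Reactants: 15 6α-(tert-butyldimethylsilyloxy)-4β-(triethylsilyloxy)-5α-11,12,13-trinordauc-8-en-14-ol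
Product: 17 6α-(tert-butyldimethylsilyloxy)-4β-(triethylsilyloxy)-5α-11,12,13-trinordauc-8-ene, via allylic mesylate 16 (not isolated)
Conditions: MsCl, Et3N, THF, −20 °C; then LiEt3BH, −20 → 0 °C
Reagents that add atoms: methanesulfonyl chloride, CS(=O)(=O)Cl (atoms retained in 16 only)
Why: Sulfonylation of the primary allylic alcohol and direct SN2 hydride displacement by Super-Hydride at the unhindered primary carbon (favoured over SN2′ at the secondary C9) convert CH2OH into the C14 methyl without moving C8=C9.

Step 11
Reactants: 17 6α-(tert-butyldimethylsilyloxy)-4β-(triethylsilyloxy)-5α-11,12,13-trinordauc-8-ene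
Product: 18 6α-(tert-butyldimethylsilyloxy)-5α-11,12,13-trinordauc-8-en-4β-ol
Conditions: PPTS (cat.), MeOH/CH2Cl2, 0 °C → rt
Reagents that add atoms: none
Why: Acid-catalysed methanolysis selective for the triethylsilyl ether, which is far more labile to acid than the secondary tert-butyldimethylsilyl ether; C–O bonds and stereocentres are untouched.

Step 12
Reactants: 18 6α-(tert-butyldimethylsilyloxy)-5α-11,12,13-trinordauc-8-en-4β-ol
Product: 19 6α-(tert-butyldimethylsilyloxy)-5α-11,12,13-trinordauc-8-en-4-one
Conditions: Dess–Martin periodinane, CH2Cl2, 0 °C → rt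
Reagents that add atoms: none
Why: Dess–Martin oxidation of a secondary alcohol under near-neutral conditions, which should spare the C5 stereocentre α to the new ketone and the β-silyloxy group at C6.

Step 13
Reactants: 19 6α-(tert-butyldimethylsilyloxy)-5α-11,12,13-trinordauc-8-en-4-one
Product: 20 6α-(tert-butyldimethylsilyloxy)-5α-dauc-8-en-4β-ol
Conditions: i-PrMgCl, CeCl3 (anhydrous), THF, −78 → 0 °C
Reagents that add atoms: isopropylmagnesium chloride, CC(C)[Mg]Cl
Why: Organocerium 1,2-addition (weakly basic, so enolisation at C5, β-elimination of the C6 silyloxy group and hydride transfer are suppressed): the reagent should approach C4 on the α face past H5, because the β trajectory is blocked by the nearly eclipsed C5–C6 bond with its substituents and by the C15 methyl, which sets C4 as 4β-OH/4α-isopropyl.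

Step 14
Reactants: 20 6α-(tert-butyldimethylsilyloxy)-5α-dauc-8-en-4β-ol
Product: 21 5α-dauc-8-ene-4β,6α-diol (jaeschkeanadiol)
Conditions: TBAF, THF, rt → 45 °C
Reagents that add atoms: none
Why: Fluoride-mediated cleavage of the silyl ether at silicon, leaving the tertiary alcohol, the alkene and all stereocentres untouched.

Step 15
Reactants: 21 5α-dauc-8-ene-4β,6α-diol
Product: 22 8α,9α-epoxy-5α-daucane-4β,6α-diol
Conditions: VO(acac)2 (5 mol %), t-BuOOH (decane), CH2Cl2, 0 °C → rt
Reagents that add atoms: tert-butyl hydroperoxide, CC(C)(C)OO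
Why: Hydroxyl-directed vanadium-catalysed epoxidation: the vanadium alkoxide of the homoallylic 6α-OH should deliver the peroxide oxygen to the α face of C8=C9, the face also left open by the β C15 methyl, which sets C8 and C9 as the α-epoxide.

Step 16
Reactants: 22 8α,9α-epoxy-5α-daucane-4β,6α-diol
Product: 23 8α,9α-epoxy-4β-hydroxy-5α-daucan-6α-yl benzoate (target, 1R,4R,5S,6S,8R,9S)
Conditions: Bz2O, DMAP (cat.), Et3N, CH2Cl2, rt
Reagents that add atoms: benzoic anhydride, O=C(OC(=O)c1ccccc1)c1ccccc1
Why: DMAP-catalysed acylation, selective for the secondary C6 hydroxyl because the tertiary C4 hydroxyl is too hindered; the chloride-free, non-acidic medium leaves the epoxide intact.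

Compound list

1 | 3-methylcyclopent-2-en-1-one | CC1=CC(=O)CC1 | starting material
2 | trans-2,3-dibromo-3-methylcyclopentan-1-one (racemic, one enantiomer drawn) | C[C@]1(Br)CCC(=O)[C@@H]1Br | intermediate (not isolated)
3 | 2-bromo-3-methylcyclopent-2-en-1-one | CC1=C(Br)C(=O)CC1 | intermediate
4 | (S)-2-bromo-3-methylcyclopent-2-en-1-ol | O[C@H]1CCC(C)=C1Br | intermediate
5 | (S)-[(2-bromo-3-methylcyclopent-2-en-1-yl)oxy]triethylsilane | CC[Si](CC)(CC)O[C@H]1CCC(C)=C1Br | intermediate
6 | tributyl(vinyl)stannane | C=C[Sn](CCCC)(CCCC)CCCC | starting material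
7 | (S)-triethyl[(3-methyl-2-vinylcyclopent-2-en-1-yl)oxy]silane | C=CC1=C(C)CC[C@@H]1O[Si](CC)(CC)CC | intermediate
8 | methyl but-3-enoate | COC(=O)CC=C | starting material
9 | methyl 2-diazobut-3-enoate | COC(=O)C(=[N+]=[N-])C=C | intermediate
10 | methyl (1S,2S)-2-[(5S)-2-methyl-5-(triethylsilyloxy)cyclopent-1-en-1-yl]-1-vinylcyclopropane-1-carboxylate | C=C[C@@]1(C(=O)OC)C[C@H]1C2=C(C)CC[C@@H]2O[Si](CC)(CC)CC | intermediate (not isolated)
11 | methyl (1R,4S)-4β-(triethylsilyloxy)-11,12,13-trinordauca-5,8-dien-14-oate [methyl (3S,8aR)-8a-methyl-3-(triethylsilyloxy)-1,2,3,5,8,8a-hexahydroazulene-6-carboxylate] | COC(=O)C1=CC[C@@]2(C)CC[C@H](O[Si](CC)(CC)CC)C2=CC1 | intermediate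
12 | C6α-alkylborane of 11 (drawn as RBH2; 5α-H) | CC[Si](CC)(CC)O[C@H]1CC[C@]2(C)CC=C(C(=O)OC)C[C@H](B)[C@H]21 | intermediate (not isolated)
13 | methyl 6α-hydroxy-4β-(triethylsilyloxy)-5α-11,12,13-trinordauc-8-en-14-oate | CC[Si](CC)(CC)O[C@H]1CC[C@]2(C)CC=C(C(=O)OC)C[C@H](O)[C@H]21 | intermediate
14 | methyl 6α-(tert-butyldimethylsilyloxy)-4β-(triethylsilyloxy)-5α-11,12,13-trinordauc-8-en-14-oate | CC[Si](CC)(CC)O[C@H]1CC[C@]2(C)CC=C(C(=O)OC)C[C@H](O[Si](C)(C)C(C)(C)C)[C@H]21 | intermediate
15 | 6α-(tert-butyldimethylsilyloxy)-4β-(triethylsilyloxy)-5α-11,12,13-trinordauc-8-en-14-ol | CC[Si](CC)(CC)O[C@H]1CC[C@]2(C)CC=C(CO)C[C@H](O[Si](C)(C)C(C)(C)C)[C@H]21 | intermediate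
16 | 14-methanesulfonate of 15 | CC[Si](CC)(CC)O[C@H]1CC[C@]2(C)CC=C(COS(C)(=O)=O)C[C@H](O[Si](C)(C)C(C)(C)C)[C@H]21 | intermediate (not isolated)
17 | 6α-(tert-butyldimethylsilyloxy)-4β-(triethylsilyloxy)-5α-11,12,13-trinordauc-8-ene | CC[Si](CC)(CC)O[C@H]1CC[C@]2(C)CC=C(C)C[C@H](O[Si](C)(C)C(C)(C)C)[C@H]21 | intermediate
18 | 6α-(tert-butyldimethylsilyloxy)-5α-11,12,13-trinordauc-8-en-4β-ol | O[C@H]1CC[C@]2(C)CC=C(C)C[C@H](O[Si](C)(C)C(C)(C)C)[C@H]21 | intermediate
19 | 6α-(tert-butyldimethylsilyloxy)-5α-11,12,13-trinordauc-8-en-4-one | O=C1CC[C@]2(C)CC=C(C)C[C@H](O[Si](C)(C)C(C)(C)C)[C@H]21 | intermediate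
20 | 6α-(tert-butyldimethylsilyloxy)-5α-dauc-8-en-4β-ol (4α-isopropyl) | CC(C)[C@]1(O)CC[C@]2(C)CC=C(C)C[C@H](O[Si](C)(C)C(C)(C)C)[C@H]21 | intermediate
21 | 5α-dauc-8-ene-4β,6α-diol (jaeschkeanadiol) | CC(C)[C@]1(O)CC[C@]2(C)CC=C(C)C[C@H](O)[C@H]21 | intermediate
22 | 8α,9α-epoxy-5α-daucane-4β,6α-diol | CC(C)[C@]1(O)CC[C@]2(C)C[C@@H]3O[C@]3(C)C[C@H](O)[C@H]21 | intermediate
23 | 8α,9α-epoxy-4β-hydroxy-5α-daucan-6α-yl benzoate (CNP0340059.1) | CC(C)[C@]1(O)CC[C@]2(C)C[C@@H]3O[C@]3(C)C[C@H](OC(=O)c3ccccc3)[C@H]21 | target

Total step count: 16. Longest linear sequence: 15 steps (steps 1–4 and 6–16); step 5 is a one-step branch.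

Steps most likely to fail

Step 6. Carbene transfer may be diverted (loss of 9 by electrocyclisation to a pyrazole before it meets the catalyst, carbene dimerisation, C–H functionalisation at the doubly activated C4–H), or the substrate may override the catalyst in the cyclopropanation and erode the C1 configuration. The fallback sets out from 7 and uses a stable, more selective carbene precursor. Methyl acetoacetate is converted by diazo transfer (p-ABSA, Et3N, MeCN) into methyl 2-diazo-3-oxobutanoate F1, which is silylated (TBSOTf, Et3N, CH2Cl2, 0 °C) to the bench-stable methyl 2-diazo-3-(tert-butyldimethylsilyloxy)but-3-enoate F2. With a phthalimido-adamantylacetate dirhodium catalyst (Rh2(PTAD)4, enantiomer chosen in a test reaction), 7 and F2 should give, by the same cyclopropanation/Cope sequence, the 9-silyloxy cycloadduct F3. One equivalent of TBAF with PhNTf2 in THF at −78 °C should convert the labile silyl enol ether into the enol triflate F4 while the C4 triethylsilyl ether survives. Palladium-catalysed formate reduction (Pd(OAc)2, PPh3, Bu3N, HCO2H, DMF, 60 °C) then removes the C9 oxygen and comes back to the route at 11.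

Step 7. Borane may also reduce or hydroborate the enoate, or add in part to the β face and give the cis ring fusion. The fallback sets out from 11 and introduces the C6 oxygen without borane. The ester is reduced with DIBAL-H to the allylic alcohol F5, which is deoxygenated through its mesylate F6 (MsCl, Et3N; then LiEt3BH) to the C8-methyl diene F7. TBAF frees the allylic alcohol F8 and Dess–Martin oxidation gives the dienone F9. Nucleophilic epoxidation (t-BuOOH, DBU, CH2Cl2, 0 °C) touches only the enone and should place oxygen on C6 from the α face, giving the 5α,6α-epoxy ketone F10. Samarium diiodide (THF/MeOH, −78 °C) cleaves the C5–O bond, and protonation of the samarium enolate on the α face should give the 6α-hydroxy-5α ketone F11. Silylation of F11 (TBSOTf, 2,6-lutidine) comes back to the route at 19.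

Step 13. At the hindered, enolisable ketone the isopropyl reagent may act as a base (epimerisation at C5, loss of the C6 silyloxy group by β-elimination) or as a hydride donor instead of adding. The fallback sets out from 19 and builds the isopropyl group in two stages. Isopropenylmagnesium bromide with CeCl3 (THF, −78 °C), an sp2 reagent that is smaller, less basic and cannot transfer a β-hydride, should add from the same α face to give the isopropenyl carbinol F12. Hydrogenation with Wilkinson's catalyst (RhCl(PPh3)3, H2 1 atm, benzene, rt), which reduces the 1,1-disubstituted alkene in preference to the trisubstituted C8=C9, comes back to the route at 20.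

Further compounds

F1 | step 6 | methyl 2-diazo-3-oxobutanoate | COC(=O)C(=[N+]=[N-])C(C)=O
F2 | step 6 | methyl 2-diazo-3-(tert-butyldimethylsilyloxy)but-3-enoate | COC(=O)C(=[N+]=[N-])C(=C)O[Si](C)(C)C(C)(C)C
F3 | step 6 | methyl 9-(tert-butyldimethylsilyloxy)-4β-(triethylsilyloxy)-11,12,13-trinordauca-5,8-dien-14-oate | COC(=O)C1=C(O[Si](C)(C)C(C)(C)C)C[C@@]2(C)CC[C@H](O[Si](CC)(CC)CC)C2=CC1
F4 | step 6 | methyl 4β-(triethylsilyloxy)-9-(trifluoromethanesulfonyloxy)-11,12,13-trinordauca-5,8-dien-14-oate | COC(=O)C1=C(OS(=O)(=O)C(F)(F)F)C[C@@]2(C)CC[C@H](O[Si](CC)(CC)CC)C2=CC1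
F5 | step 7 | 4β-(triethylsilyloxy)-11,12,13-trinordauca-5,8-dien-14-ol | OCC1=CC[C@@]2(C)CC[C@H](O[Si](CC)(CC)CC)C2=CC1
F6 | step 7 | 14-methanesulfonate of F5 | CS(=O)(=O)OCC1=CC[C@@]2(C)CC[C@H](O[Si](CC)(CC)CC)C2=CC1
F7 | step 7 | 4β-(triethylsilyloxy)-11,12,13-trinordauca-5,8-diene | CC1=CC[C@@]2(C)CC[C@H](O[Si](CC)(CC)CC)C2=CC1
F8 | step 7 | 11,12,13-trinordauca-5,8-dien-4β-ol | CC1=CC[C@@]2(C)CC[C@H](O)C2=CC1
F9 | step 7 | 11,12,13-trinordauca-5,8-dien-4-one | CC1=CC[C@@]2(C)CCC(=O)C2=CC1
F10 | step 7 | 5α,6α-epoxy-11,12,13-trinordauc-8-en-4-one | O=C1CC[C@]2(C)CC=C(C)C[C@@H]3O[C@@]321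
F11 | step 7 | 6α-hydroxy-5α-11,12,13-trinordauc-8-en-4-one | O=C1CC[C@]2(C)CC=C(C)C[C@H](O)[C@H]21
F12 | step 13 | 6α-(tert-butyldimethylsilyloxy)-4α-isopropenyl-5α-11,12,13-trinordauc-8-en-4β-ol | C=C(C)[C@]1(O)CC[C@]2(C)CC=C(C)C[C@H](O[Si](C)(C)C(C)(C)C)[C@H]21
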